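## Retrosynthetic overview

1. Numbering used: ring C1 (C=O), C2=C3, C4 (CH–OAc), C5 (C–OH), side-chain carbinol C1′. The cut is C1′–C5. C5 is the α-carbon of the C1 ketone and C1′ is a carbinol carbon, so this bond is the Cα–Cβ bond of an aldol (O=C1–C5–C1′–OH). C5 also carries one of the two vicinal ring oxygens (O4/O5), which can be tied as a cis-fused 1,3-dioxolane; this makes the C5 enolate easy to form, rigid and open on one face only.
2. Fragments: tridecanal and the lithium enolate of the chiral-pool acetonide enone 1. In the enolate only C4 is stereogenic; one aldol event relays it to C5 (ring fusion) and to C1′ (closed chair).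
3. End game: C1′–OH is masked as a TIPS ether, the dioxolane is hydrolysed, and the relay centre C4 is inverted by a Mitsunobu reaction with AcOH. This installs the acetate and the 4,5-trans relation in one operation; desilylation then gives the target.
4. Rings: the cyclopentenone ring is bought with 1 and no ring is formed; the temporary dioxolane ring is removed in step 3.

Key step: step 1

Assumption: the (3aS,6aS)-antipode of the ribose-derived acetonide enone (compound 1) is taken as a purchasable chiral-pool compound, like its (3aR,6aR)-antipode.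

## Route

Step 1
Reactants: 1 (3aS,6aS)-2,2-dimethyl-3a,6a-dihydro-4H-cyclopenta[d][1,3]dioxol-4-one; 2 tridecanal
Product: 5 (3aS,6aS)-3a-[(1S)-1-hydroxytridecyl]-2,2-dimethyl-3a,6a-dihydro-4H-cyclopenta[d][1,3]dioxol-4-one, via lithium dienolate 3 (not isolated), via lithium aldolate 4 (not isolated)
Conditions: LiHMDS (1.05 equiv), THF, −78 °C; then 2, −78 °C; AcOH quench at −78 °C
Reagents that add atoms: none
Why: LiHMDS removes the C5–H (α to C1=O and acidified by O5) to give the cross-conjugated lithium dienolate 3, which adds to tridecanal through a closed six-membered chair (Zimmerman–Traxler) transition state; this is a directed lithium-enolate aldol addition, the closest known reaction type being the α′-aldol additions of 4-oxygenated cyclopent-2-enone enolates to aliphatic aldehydes. No ring is closed, and the cis-fused dioxolane is carried through unchanged. C5: only C4 is stereogenic in 3, and because a trans-fused 5/5 ketal cannot form, the aldehyde must bond to the face of C5 opposite O4 (the convex face), which fixes C5 with O5 cis to O4. C1′: in the chair the dioxolane oxygen on C5 is cis to OLi (a Z-type substituent) and the C12 chain sits equatorial, which should place O5 and O1′ syn and give 1′S. The step needs α′- rather than γ-deprotonation and C–C bond formation at C5 rather than reaction at oxygen; the kinetic amide base at −78 °C and the extra acidity of the α-alkoxy C5–H secure this, and loss of O4 from 3 by β-elimination is disfavoured because it would give an antiaromatic cyclopentadienone.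

Step 2
Reactants: 5 (3aS,6aS)-3a-[(1S)-1-hydroxytridecyl]-2,2-dimethyl-3a,6a-dihydro-4H-cyclopenta[d][1,3]dioxol-4-one
Product: 6 (3aR,6aS)-2,2-dimethyl-3a-[(1S)-1-(triisopropylsilyloxy)tridecyl]-3a,6a-dihydro-4H-cyclopenta[d][1,3]dioxol-4-one
Conditions: TIPSOTf, 2,6-lutidine, CH2Cl2, 0 °C → rt
Reagents that add atoms: triisopropylsilyl trifluoromethanesulfonate, CC(C)[Si](C(C)C)(C(C)C)OS(=O)(=O)C(F)(F)F
Why: O-silylation with a silyl triflate (silyl ether formation) works on hindered secondary carbinols, and since C5 bears no hydrogen the weak base opens neither enolisation nor retro-aldol; no stereocenter is touched (the 3a descriptor becomes R only because the silyloxy carbon now outranks C6a).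

Step 3
Reactants: 6 (3aR,6aS)-2,2-dimethyl-3a-[(1S)-1-(triisopropylsilyloxy)tridecyl]-3a,6a-dihydro-4H-cyclopenta[d][1,3]dioxol-4-one
Product: 7 (4S,5R)-4,5-dihydroxy-5-[(1S)-1-(triisopropylsilyloxy)tridecyl]cyclopent-2-en-1-one (cis-4,5-diol)
Conditions: TFA–H2O (9:1), CH2Cl2, 0 °C → rt
Reagents that add atoms: none
Why: Acid-catalysed ketal hydrolysis breaks only the O–CMe2 bonds, so C4 and C5 keep their configuration, and the hindered secondary TIPS ether should be far more acid-stable than the dioxolane.

Step 4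
Reactants: 7 (4S,5R)-4,5-dihydroxy-5-[(1S)-1-(triisopropylsilyloxy)tridecyl]cyclopent-2-en-1-one
Product: 9 (1R,5R)-5-hydroxy-4-oxo-5-[(1S)-1-(triisopropylsilyloxy)tridecyl]cyclopent-2-en-1-yl acetate, via C4 oxyphosphonium acetate 8 (not isolated)
Conditions: PPh3, DIAD, AcOH, THF, 0 °C → rt
Reagents that add atoms: acetic acid, CC(=O)O
Why: Mitsunobu esterification: the only substitutable hydroxyl (secondary, allylic C4–OH; the tertiary C5–OH cannot be displaced and, being cis, cannot close an epoxide) is activated as oxyphosphonium 8 and displaced by acetate in an SN2 step with inversion (4S → 4R), which sets the 4,5-trans relation and installs the acetyl group at once.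

Step 5
Reactants: 9 (1R,5R)-5-hydroxy-4-oxo-5-[(1S)-1-(triisopropylsilyloxy)tridecyl]cyclopent-2-en-1-yl acetate
Product: 10 (1R,5S)-5-hydroxy-5-[(1S)-1-hydroxytridecyl]-4-oxocyclopent-2-en-1-yl acetate (target)
Conditions: HF·pyridine, THF–pyridine, 0 °C → rt
Reagents that add atoms: none
Why: Fluoride-mediated Si–O cleavage (desilylation) under buffered acidic conditions needs no base, so the allylic acetate should neither migrate nor eliminate, and the enone and all three stereocenters are untouched.

## Compound list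

1 | (3aS,6aS)-2,2-dimethyl-3a,6a-dihydro-4H-cyclopenta[d][1,3]dioxol-4-one | CC1(C)O[C@@H]2C(=O)C=C[C@@H]2O1 | starting material
2 | tridecanal | CCCCCCCCCCCCC=O | starting material
3 | lithium (6aS)-2,2-dimethyl-6aH-cyclopenta[d][1,3]dioxol-4-olate (cross-conjugated dienolate of 1) | CC1(C)OC2=C(O[Li])C=C[C@@H]2O1 | intermediate (not isolated)
4 | lithium (1S)-1-[(3aS,6aS)-2,2-dimethyl-4-oxo-4,6a-dihydro-3aH-cyclopenta[d][1,3]dioxol-3a-yl]tridecan-1-olate | CCCCCCCCCCCC[C@H](O[Li])[C@]12OC(C)(C)O[C@H]1C=CC2=O | intermediate (not isolated)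
5 | (3aS,6aS)-3a-[(1S)-1-hydroxytridecyl]-2,2-dimethyl-3a,6a-dihydro-4H-cyclopenta[d][1,3]dioxol-4-one | CCCCCCCCCCCC[C@H](O)[C@]12OC(C)(C)O[C@H]1C=CC2=O | intermediate
6 | (3aR,6aS)-2,2-dimethyl-3a-[(1S)-1-(triisopropylsilyloxy)tridecyl]-3a,6a-dihydro-4H-cyclopenta[d][1,3]dioxol-4-one | CCCCCCCCCCCC[C@H](O[Si](C(C)C)(C(C)C)C(C)C)[C@]12OC(C)(C)O[C@H]1C=CC2=O | intermediate
7 | (4S,5R)-4,5-dihydroxy-5-[(1S)-1-(triisopropylsilyloxy)tridecyl]cyclopent-2-en-1-one (cis-diol) | CCCCCCCCCCCC[C@H](O[Si](C(C)C)(C(C)C)C(C)C)[C@@]1(O)C(=O)C=C[C@@H]1O | intermediate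
8 | triphenyl{[(1S,5S)-5-hydroxy-4-oxo-5-[(1S)-1-(triisopropylsilyloxy)tridecyl]cyclopent-2-en-1-yl]oxy}phosphonium acetate | CCCCCCCCCCCC[C@H](O[Si](C(C)C)(C(C)C)C(C)C)[C@@]1(O)C(=O)C=C[C@@H]1O[P+](c1ccccc1)(c1ccccc1)c1ccccc1.CC(=O)[O-] | intermediate (not isolated)
9 | (1R,5R)-5-hydroxy-4-oxo-5-[(1S)-1-(triisopropylsilyloxy)tridecyl]cyclopent-2-en-1-yl acetate | CCCCCCCCCCCC[C@H](O[Si](C(C)C)(C(C)C)C(C)C)[C@@]1(O)C(=O)C=C[C@H]1OC(C)=O | intermediate
10 | (1R,5S)-5-hydroxy-5-[(1S)-1-hydroxytridecyl]-4-oxocyclopent-2-en-1-yl acetate | CCCCCCCCCCCC[C@H](O)[C@@]1(O)C(=O)C=C[C@H]1OC(C)=O | target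

## Step count and risks

Total step count: 5. Longest linear sequence: 5 steps (from 1 or 2).

Steps most likely to fail, most at risk first:

Step 4. What may go wrong: the SN2 displacement at C4 is slowed by the fully substituted C5 next to it, because the nucleophile has to enter syn to the C5 side chain. O-acylation with retention, SN2′ attack at C2 or plain non-conversion may then take over. Fallback (sets out from 7, returns at 9): the cis-diol is closed with SOCl2/Et3N (CH2Cl2, 0 °C) to the 4,5-cyclic sulfite F1. RuCl3 (cat.)/NaIO4 (MeCN–H2O, 0 °C) oxidises it to the 4,5-cyclic sulfate F2. CsOAc in DMF should open this much stronger electrophile at the secondary allylic C4 with inversion, giving the caesium 5-O-sulfate of the 4-acetate F3. Catalytic H2SO4 with one equivalent of water in THF then cleaves the sulfate monoester to 9.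

Step 1. What may go wrong: insufficient discrimination between the two faces of the aldehyde (C1′ epimers), or retro-aldol equilibration on warming. Fallback (sets out from 1 and 2, returns at 5): C1′ is set by reduction instead of in the C–C bond formation. The aldol is run as in step 1, and the mixture of 5 and its C1′ epimer F4 is oxidised with Dess–Martin periodinane (CH2Cl2, rt) to the single 3a-tridecanoyl ketone F5. Reagent-controlled CBS reduction of the saturated, α-alkoxy side-chain ketone ((R)-Me-CBS, catecholborane, toluene, −78 °C; quaternary C5 as the large and the alkyl CH2 as the small substituent) should then give 5.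

Step 3. What may go wrong: partial loss of the silyl ether, or degradation of the cis-diol enone, during the acid treatment that the robust cis-fused ketal needs. Fallback (sets out from 5, returns at 10): C1′–OH is masked as an acid-inert chloroacetate instead of a silyl ether. Chloroacetic anhydride/pyridine (CH2Cl2, 0 °C) gives the chloroacetate F6, and aqueous TFA removes the acetonide to give the diol F7. The Mitsunobu reaction of step 4 (PPh3, DIAD, AcOH, THF) gives the 4-acetate F8. Thiourea/NaHCO3 (EtOH, 40 °C) then removes the chloroacetate selectively in the presence of the acetate and gives 10 directly, which also bypasses step 5.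

## Further compounds

F1 | step 4 | 4,5-cyclic sulfite of diol 7 (O4,O5-sulfinyl, both S-epimers) | CCCCCCCCCCCC[C@H](O[Si](C(C)C)(C(C)C)C(C)C)[C@]12OS(=O)O[C@H]1C=CC2=O
F2 | step 4 | 4,5-cyclic sulfate of diol 7 | CCCCCCCCCCCC[C@H](O[Si](C(C)C)(C(C)C)C(C)C)[C@]12OS(=O)(=O)O[C@H]1C=CC2=O
F3 | step 4 | caesium (1R,5R)-5-acetoxy-2-oxo-1-[(1S)-1-(triisopropylsilyloxy)tridecyl]cyclopent-3-en-1-yl sulfate | CCCCCCCCCCCC[C@H](O[Si](C(C)C)(C(C)C)C(C)C)[C@@]1(OS(=O)(=O)[O-])C(=O)C=C[C@H]1OC(C)=O.[Cs+]
F4 | step 1 | (3aS,6aS)-3a-[(1R)-1-hydroxytridecyl]-2,2-dimethyl-3a,6a-dihydro-4H-cyclopenta[d][1,3]dioxol-4-one (C1′ epimer of 5) | CCCCCCCCCCCC[C@@H](O)[C@]12OC(C)(C)O[C@H]1C=CC2=O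
F5 | step 1 | (3aR,6aS)-2,2-dimethyl-3a-tridecanoyl-3a,6a-dihydro-4H-cyclopenta[d][1,3]dioxol-4-one | CCCCCCCCCCCCC(=O)[C@]12OC(C)(C)O[C@H]1C=CC2=O
F6 | step 3 | (1S)-1-[(3aS,6aS)-2,2-dimethyl-4-oxo-4,6a-dihydro-3aH-cyclopenta[d][1,3]dioxol-3a-yl]tridecyl 2-chloroacetate | CCCCCCCCCCCC[C@H](OC(=O)CCl)[C@]12OC(C)(C)O[C@H]1C=CC2=O
F7 | step 3 | (1S)-1-[(1R,5S)-1,5-dihydroxy-2-oxocyclopent-3-en-1-yl]tridecyl 2-chloroacetate (cis-diol) | CCCCCCCCCCCC[C@H](OC(=O)CCl)[C@@]1(O)C(=O)C=C[C@@H]1O
F8 | step 3 | (1S)-1-[(1S,5R)-5-acetoxy-1-hydroxy-2-oxocyclopent-3-en-1-yl]tridecyl 2-chloroacetate | CCCCCCCCCCCC[C@H](OC(=O)CCl)[C@@]1(O)C(=O)C=C[C@H]1OC(C)=O
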